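Carotenoid numbering is used (unprimed atoms for the keto half, primed atoms for the ε half).

**Plan**

1. Cuts: C11=C12 and C11'=C12' (two Horner–Wadsworth–Emmons olefinations on a symmetrical ten-carbon bisphosphonate), C7'=C8' (olefination of a ring aldehyde), O–C19 together with C9–C10 (Morita–Baylis–Hillman bond, then SN2' esterification), C8–C9 and C6–C7.
2. Enabling feature: in the ε-ring, C6' lies between quaternary C1' and the C4'=C5' alkene and carries chain carbon C7'. Drawing C7' back into the ring gives a seven-membered ring with an allylic C6'–C7' oxirane. A shift of C1' from C7' to C6' rebuilds the six-membered ring, expels C7' as CHO, fixes C6' and keeps C4'=C5' out of conjugation.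
3. All ten carbons of that seven-membered ring come from (+)-3-carene (C7 = C1', C6 = C2', C5 = C3', C4 = C4', C3 = C5', C2 = C6', C1 = C7'), by allylic oxidation and norcaradiene-type opening.
4. Forward order: ε-ring aldehyde (steps 1–6), fifteen-carbon aldehyde, twenty-five-carbon phosphonate. In parallel, the β-ring keto aldehyde with the octenoate already in place (steps 12–19). Then union at C11=C12 and desilylation.
5. Stereochemistry: C6' comes from a Jacobsen–Katsuki epoxidation relayed by the stereospecific shift, C3' from a Corey–Bakshi–Shibata reduction, and C3 from (4R,6R)-actinol. The 9E alkene comes from the SN2' Mitsunobu step, and the other E alkenes from the olefinations and the ten-carbon dialdehyde.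

Key step: step 6

Assumption: compounds 8, 11, 15, 18, 24 and 26 are taken as purchasable. The stereocentres of 3-carene vanish in step 2, so either enantiomer serves.

**Step 1**
Reactants: 1 (+)-3-carene
Product: 2 car-3-en-5-one [(1R,6S)-4,7,7-trimethylbicyclo[4.1.0]hept-3-en-2-one]
Conditions: t-BuOOH, Cr(CO)6 (cat), MeCN, reflux
Reagents that add atoms: tert-butyl hydroperoxide CC(C)(C)OO
Why: Metal-catalysed allylic oxidation with t-BuOOH should abstract hydrogen at C5, since the resulting allyl radical has a tertiary terminus at C3 and takes up oxygen at its open secondary end, which gives the β-methyl enone and leaves the cyclopropane intact.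

**Step 2**
Reactants: 2 car-3-en-5-one
Product: 3 3,6,6-trimethylcyclohepta-2,4-dien-1-one (achiral)
Conditions: KOt-Bu (0.3 equiv), t-BuOH, 60 °C
Reagents that add atoms: none
Why: Reversible γ-deprotonation at C2 gives a norcaradiene-type dienolate whose disrotatory six-electron electrocyclic opening breaks the C1–C6 cyclopropane bond, and protonation of the cycloheptatrienolate at the α-carbon gives the conjugated seven-membered dienone, the same valence isomerisation by which car-3-en-2-one goes to eucarvone.

**Step 3**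
Reactants: 3 3,6,6-trimethylcyclohepta-2,4-dien-1-one
Product: 4 (1S,7R)-2,6,6-trimethyl-8-oxabicyclo[5.1.0]oct-2-en-4-one
Conditions: (S,S)-N,N'-bis(3,5-di-tert-butylsalicylidene)-1,2-cyclohexanediaminomanganese chloride (5 mol %), 4-phenylpyridine N-oxide (cat), aq NaOCl (pH 11.3), CH2Cl2, 0 °C
Reagents that add atoms: sodium hypochlorite [Na+].[O-]Cl
Why: Jacobsen–Katsuki epoxidation should pick the cis-disubstituted conjugated γ,δ-alkene over the carbonyl-deactivated trisubstituted α,β-alkene, and because this alkene (sp2 carbon on one side, CMe2 on the other, both tied in a ring) has the shape of a 2,2-dimethylchromene, the (S,S)-catalyst is expected to deliver the (1S,7R)-oxirane.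

**Step 4**
Reactants: 4 (1S,7R)-epoxy enone
Product: 5 (1S,4R,7R)-2,6,6-trimethyl-8-oxabicyclo[5.1.0]oct-2-en-4-ol
Conditions: (S)-2-methyl-CBS-oxazaborolidine (20 mol %), catecholborane, toluene, −78 °C; then H2O
Reagents that add atoms: none
Why: Corey–Bakshi–Shibata reduction under catalyst control, with the alkenyl arm as the large and the CH2 arm as the small substituent, should give the 4R (C3' R) allylic alcohol trans to the oxirane oxygen, while catecholborane at low temperature leaves the vinyl oxirane alone.

**Step 5**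
Reactants: 5 (1S,4R,7R)-epoxy alcohol
Product: 6 (1S,4R,7R)-4-(tert-butyldimethylsilyloxy)-2,6,6-trimethyl-8-oxabicyclo[5.1.0]oct-2-ene
Conditions: TBSCl, imidazole, DMF, rt
Reagents that add atoms: tert-butyldimethylsilyl chloride CC(C)(C)[Si](C)(C)Cl
Why: Standard silylation of the secondary allylic alcohol masks the hydroxyl against the Lewis acid, the carbanions and the hydride of the following steps.

**Step 6**
Reactants: 6 silyl-protected seven-membered vinyl oxirane
Product: 7 (1R,4R)-4-(tert-butyldimethylsilyloxy)-2,6,6-trimethylcyclohex-2-ene-1-carbaldehyde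
Conditions: MeAl(OAr)2 (Ar = 4-bromo-2,6-di-tert-butylphenyl, 20 mol %), CH2Cl2, −78 → −40 °C
Reagents that add atoms: none
Why: The crowded aluminium Lewis acid binds the oxirane oxygen, the C6'–O bond (allylic to C4'=C5') lengthens, and the C7'–C1' ring bond shifts to C6' from the face opposite the departing oxygen while C7' becomes the aldehyde carbon; this is a Meinwald (semipinacol-type) epoxide-to-aldehyde rearrangement, and the closest known types are the organoaluminium-promoted rearrangement of epoxides to aldehydes with anti migration and the ring contraction of cyclic 1,3-diene monoepoxides. The six-membered ring C1'–C6' is closed by this 1,2-alkyl shift out of the seven-membered carbocycle, a ring contraction by one atom (C7' is expelled) and not an exo or endo cyclisation. The only new stereocentre, C6', is set by inversion at the oxirane carbon, so the (1S,7R)-oxirane gives 6'R, trans to the untouched C3' silyl ether. The step needs cleavage at C6'–O rather than C7'–O, which allylic stabilisation and the neopentyl position of C7' secure, and the other cleavage followed by a shift of the vinyl carbon C5' would give the same aldehyde with the same configuration. It also needs alkyl shift rather than hydride shift, which is favoured by the quaternary migrating carbon C1', the relief of seven-ring strain and the preference of the crowded aluminium centre for the slimmer aldehyde complex. Low temperature and the non-basic medium should keep C4'=C5' out of conjugation and C6' from epimerising.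

**Step 7**
Reactants: 7 ε-ring aldehyde; 8 diethyl [(2E)-3-cyano-2-methylprop-2-en-1-yl]phosphonate
Product: 9 (2E,4E)-5-[(1R,4R)-4-(tert-butyldimethylsilyloxy)-2,6,6-trimethylcyclohex-2-en-1-yl]-3-methylpenta-2,4-dienenitrile
Conditions: 8, NaN(SiMe3)2, THF, −78 °C; then 7, −78 → 0 °C
Reagents that add atoms: none
Why: Horner–Wadsworth–Emmons olefination with the vinylogous cyano-stabilised phosphonate anion, run cold so that carbonyl addition outruns enolisation at the hindered C6'–H, should give the 7'E,9'E dienenitrile.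

**Step 8**
Reactants: 9 dienenitrile
Product: 10 (2E,4E)-5-[(1R,4R)-4-(tert-butyldimethylsilyloxy)-2,6,6-trimethylcyclohex-2-en-1-yl]-3-methylpenta-2,4-dienal
Conditions: i-Bu2AlH, toluene, −78 °C; then wet silica gel, 0 °C
Reagents that add atoms: water O
Why: Partial reduction of the nitrile with i-Bu2AlH and hydrolysis of the aluminium imide on work-up gives the dienal without touching the silyl ether or the alkenes.

**Step 9**
Reactants: 11 (2E,4E,6E)-2,7-dimethylocta-2,4,6-trienedial
Product: 12 (2E,4E,6E)-2,7-dimethylocta-2,4,6-triene-1,8-diol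
Conditions: NaBH4, MeOH/THF, 0 °C
Reagents that add atoms: none
Why: Borohydride 1,2-reduction of both conjugated aldehyde groups keeps the all-E triene.

**Step 10**
Reactants: 12 triene diol
Product: 13 tetraethyl [(2E,4E,6E)-2,7-dimethylocta-2,4,6-triene-1,8-diyl]bis(phosphonate)
Conditions: P(OEt)3, ZnI2, THF, reflux
Reagents that add atoms: triethyl phosphite CCOP(OCC)OCC
Why: The ZnI2-promoted direct conversion of allylic alcohols into phosphonates (transesterification to the allyl phosphite, then Arbuzov-type rearrangement at the primary carbon) gives the symmetrical bisphosphonate in one operation.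

**Step 11**
Reactants: 10 fifteen-carbon aldehyde; 13 bisphosphonate
Product: 14 diethyl [(2E,4E,6E,8E,10E,12E)-13-[(1R,4R)-4-(tert-butyldimethylsilyloxy)-2,6,6-trimethylcyclohex-2-en-1-yl]-2,7,11-trimethyltrideca-2,4,6,8,10,12-hexaen-1-yl]phosphonate
Conditions: 13 (3 equiv), NaN(SiMe3)2 (1 equiv), THF, −78 °C; then 10, −78 → 0 °C, dark
Reagents that add atoms: none
Why: Horner–Wadsworth–Emmons olefination with the mono-anion of the bisphosphonate, used in excess and recovered, should form C11'=C12' as the E alkene and stop after one olefination.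

**Step 12**
Reactants: 15 (4R,6R)-4-hydroxy-2,2,6-trimethylcyclohexan-1-one (actinol)
Product: 16 (4R,6R)-4-(tert-butyldimethylsilyloxy)-2,2,6-trimethylcyclohexan-1-one
Conditions: TBSCl, imidazole, DMF, rt
Reagents that add atoms: tert-butyldimethylsilyl chloride CC(C)(C)[Si](C)(C)Cl
Why: Standard silylation of the secondary alcohol keeps the 3R centre of the chiral pool ketone masked until the last step.

**Step 13**
Reactants: 16 silylated actinol
Product: 17 (4R)-4-(tert-butyldimethylsilyloxy)-2,6,6-trimethylcyclohex-1-en-1-yl trifluoromethanesulfonate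
Conditions: LiN(i-Pr)2, THF, −78 °C; then PhNTf2, −78 → 0 °C
Reagents that add atoms: N-phenylbis(trifluoromethanesulfonimide) O=S(=O)(N(c1ccccc1)S(=O)(=O)C(F)(F)F)C(F)(F)F
Why: The ketone can enolise only towards C5 because C1 is quaternary, so deprotonation and O-triflation give the tetrasubstituted enol triflate as one regioisomer, erasing the C5 centre on purpose and leaving C3 untouched.

**Step 14**
Reactants: 17 enol triflate; 18 (E)-2-(2-ethoxyvinyl)-4,4,5,5-tetramethyl-1,3,2-dioxaborolane
Product: 20 2-[(4R)-4-(tert-butyldimethylsilyloxy)-2,6,6-trimethylcyclohex-1-en-1-yl]acetaldehyde, via dienol ether 19 (not isolated)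
Conditions: Pd(OAc)2 (cat), SPhos, K3PO4, THF/H2O, 60 °C; then oxalic acid (cat), wet THF, rt
Reagents that add atoms: water O
Why: Suzuki–Miyaura coupling of the hindered alkenyl triflate with the 2-ethoxyvinyl boronate (an acetaldehyde anion equivalent) and mild acid hydrolysis of the dienol ether, which is protonated at C7, give the β,γ-unsaturated aldehyde with the tetrasubstituted C5=C6 alkene in place.

**Step 15**
Reactants: 20 β-ring acetaldehyde; 21 vinylmagnesium bromide
Product: 22 1-[(4R)-4-(tert-butyldimethylsilyloxy)-2,6,6-trimethylcyclohex-1-en-1-yl]but-3-en-2-ol (both C8 epimers)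
Conditions: CH2=CHMgBr, THF, −78 °C; then H2O
Reagents that add atoms: none
Why: Grignard 1,2-addition forms the C8–C9 bond, and the new carbinol centre, formed as a mixture, is removed in step 16.

**Step 16**
Reactants: 22 allylic alcohol
Product: 23 1-[(4R)-4-(tert-butyldimethylsilyloxy)-2,6,6-trimethylcyclohex-1-en-1-yl]but-3-en-2-one
Conditions: Dess–Martin periodinane, CH2Cl2, 0 °C
Reagents that add atoms: none
Why: Dess–Martin oxidation turns the allylic carbinol into the vinyl ketone under neutral conditions that should neither move the C5=C6 alkene nor add to the enone.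

**Step 17**
Reactants: 23 vinyl ketone; 24 2,2-dimethoxyacetaldehyde
Product: 25 4-hydroxy-5,5-dimethoxy-3-methylidene-1-[(4R)-4-(tert-butyldimethylsilyloxy)-2,6,6-trimethylcyclohex-1-en-1-yl]pentan-2-one (both C10 epimers)
Conditions: 24 (aq, 5 equiv), DABCO (cat), dioxane/H2O, rt
Reagents that add atoms: none
Why: In the Morita–Baylis–Hillman reaction DABCO adds to the vinyl ketone, the zwitterionic enolate attacks the reactive α,α-dialkoxy aldehyde used in excess, and loss of the amine leaves the C9–C10 bond with a carbinol centre that is erased in step 18.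

**Step 18**
Reactants: 25 Morita–Baylis–Hillman alcohol; 26 (E)-oct-2-enoic acid
Product: 27 (2E)-2-{[(4R)-4-(tert-butyldimethylsilyloxy)-2,6,6-trimethylcyclohex-1-en-1-yl]acetyl}-4,4-dimethoxybut-2-en-1-yl (2E)-oct-2-enoate
Conditions: PPh3, DIAD, THF, 0 °C
Reagents that add atoms: none
Why: The Mitsunobu reaction of a Morita–Baylis–Hillman alcohol runs in the SN2' sense, the carboxylate adding to the C19 methylene as the oxyphosphonium group leaves C10 (direct attack there is hindered and deactivated by the acetal), which installs the ester and gives the alkene with the acyl group trans to C11 to minimise allylic strain, that is 9E.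

**Step 19**
Reactants: 27 ester acetal
Product: 28 (2E)-2-{[(4R)-4-(tert-butyldimethylsilyloxy)-2,6,6-trimethylcyclohex-1-en-1-yl]acetyl}-4-oxobut-2-en-1-yl (2E)-oct-2-enoate
Conditions: Amberlyst-15, acetone/H2O, rt
Reagents that add atoms: water O
Why: Acid-resin hydrolysis of the allylic dimethyl acetal is mild enough for the secondary silyl ether and the allylic ester, and the acyl group on O19 blocks cyclisation of the cis-placed C19 oxygen onto the new aldehyde.

**Step 20**
Reactants: 14 twenty-five-carbon phosphonate; 28 keto aldehyde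
Product: 29 3,3'-bis-O-(tert-butyldimethylsilyl) ether of the target
Conditions: 14, NaN(SiMe3)2 (1 equiv), THF, −78 °C; then 28, −78 → −20 °C, dark
Reagents that add atoms: none
Why: Horner–Wadsworth–Emmons olefination of the pre-formed polyenyl phosphonate anion with the aldehyde, which is far more electrophilic than the hindered C8 ketone or the enoate, should close the chain at C11=C12 as the E alkene.

**Step 21**
Reactants: 29 bis-silyl ether
Product: 30 target, (3R,3'R,6'R)-3,3'-dihydroxy-19-[(2E)-oct-2-enoyloxy]-7,8-dihydro-β,ε-caroten-8-one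
Conditions: Bu4NF, AcOH (1:1), THF, 0 °C → rt, dark
Reagents that add atoms: none
Why: Fluoride cleavage of both secondary silyl ethers, buffered with acetic acid so that no free alkoxide attacks the allylic enoate or the base-sensitive ε end group, should release the target with all three stereocentres untouched.

**Compound list**

1 | (+)-3-carene, (1S,6R)-3,7,7-trimethylbicyclo[4.1.0]hept-3-ene | CC1=CC[C@@H]2[C@H](C1)C2(C)C | starting material
2 | car-3-en-5-one, (1R,6S)-4,7,7-trimethylbicyclo[4.1.0]hept-3-en-2-one | CC1=CC(=O)[C@@H]2[C@H](C1)C2(C)C | intermediate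
3 | 3,6,6-trimethylcyclohepta-2,4-dien-1-one | CC1=CC(=O)CC(C)(C)C=C1 | intermediate
4 | (1S,7R)-2,6,6-trimethyl-8-oxabicyclo[5.1.0]oct-2-en-4-one | CC1=CC(=O)CC(C)(C)[C@H]2O[C@@H]12 | intermediate
5 | (1S,4R,7R)-2,6,6-trimethyl-8-oxabicyclo[5.1.0]oct-2-en-4-ol | CC1=C[C@H](O)CC(C)(C)[C@H]2O[C@@H]12 | intermediate
6 | (1S,4R,7R)-4-(tert-butyldimethylsilyloxy)-2,6,6-trimethyl-8-oxabicyclo[5.1.0]oct-2-ene | CC1=C[C@H](O[Si](C)(C)C(C)(C)C)CC(C)(C)[C@H]2O[C@@H]12 | intermediate
7 | (1R,4R)-4-(tert-butyldimethylsilyloxy)-2,6,6-trimethylcyclohex-2-ene-1-carbaldehyde | O=C[C@H]1C(C)=C[C@H](O[Si](C)(C)C(C)(C)C)CC1(C)C | intermediate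
8 | diethyl [(2E)-3-cyano-2-methylprop-2-en-1-yl]phosphonate | CCOP(=O)(OCC)C/C(C)=C/C#N | starting material
9 | (2E,4E)-dienenitrile of the ε end group | N#C/C=C(C)/C=C/[C@H]1C(C)=C[C@H](O[Si](C)(C)C(C)(C)C)CC1(C)C | intermediate
10 | (2E,4E)-dienal of the ε end group (fifteen-carbon aldehyde) | O=C/C=C(C)/C=C/[C@H]1C(C)=C[C@H](O[Si](C)(C)C(C)(C)C)CC1(C)C | intermediate
11 | (2E,4E,6E)-2,7-dimethylocta-2,4,6-trienedial | O=C/C(C)=C/C=C/C=C(C)/C=O | starting material
12 | (2E,4E,6E)-2,7-dimethylocta-2,4,6-triene-1,8-diol | OC/C(C)=C/C=C/C=C(C)/CO | intermediate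
13 | tetraethyl [(2E,4E,6E)-2,7-dimethylocta-2,4,6-triene-1,8-diyl]bis(phosphonate) | CCOP(=O)(OCC)C/C(C)=C/C=C/C=C(C)/CP(=O)(OCC)OCC | intermediate
14 | all-E twenty-five-carbon hexaenyl phosphonate of the ε half | CCOP(=O)(OCC)C/C(C)=C/C=C/C=C(C)/C=C/C=C(C)/C=C/[C@H]1C(C)=C[C@H](O[Si](C)(C)C(C)(C)C)CC1(C)C | intermediate
15 | (4R,6R)-4-hydroxy-2,2,6-trimethylcyclohexan-1-one (actinol) | O=C1[C@H](C)C[C@@H](O)CC1(C)C | starting material
16 | (4R,6R)-4-(tert-butyldimethylsilyloxy)-2,2,6-trimethylcyclohexan-1-one | O=C1[C@H](C)C[C@@H](O[Si](C)(C)C(C)(C)C)CC1(C)C | intermediate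
17 | (4R)-4-(tert-butyldimethylsilyloxy)-2,6,6-trimethylcyclohex-1-en-1-yl triflate | O=S(=O)(OC1=C(C)C[C@@H](O[Si](C)(C)C(C)(C)C)CC1(C)C)C(F)(F)F | intermediate
18 | (E)-2-(2-ethoxyvinyl)-4,4,5,5-tetramethyl-1,3,2-dioxaborolane | CCO/C=C/B1OC(C)(C)C(C)(C)O1 | starting material
19 | (E)-dienol ethyl ether of the β ring | CCO/C=C/C1=C(C)C[C@@H](O[Si](C)(C)C(C)(C)C)CC1(C)C | intermediate
20 | 2-[(4R)-4-(tert-butyldimethylsilyloxy)-2,6,6-trimethylcyclohex-1-en-1-yl]acetaldehyde | O=CCC1=C(C)C[C@@H](O[Si](C)(C)C(C)(C)C)CC1(C)C | intermediate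
21 | vinylmagnesium bromide | C=C[Mg]Br | starting material
22 | β-ring but-3-en-2-ol (C8 epimers) | C=CC(O)CC1=C(C)C[C@@H](O[Si](C)(C)C(C)(C)C)CC1(C)C | intermediate
23 | β-ring but-3-en-2-one (vinyl ketone) | C=CC(=O)CC1=C(C)C[C@@H](O[Si](C)(C)C(C)(C)C)CC1(C)C | intermediate
24 | 2,2-dimethoxyacetaldehyde | COC(OC)C=O | starting material
25 | Morita–Baylis–Hillman alcohol (C10 epimers) | C=C(C(O)C(OC)OC)C(=O)CC1=C(C)C[C@@H](O[Si](C)(C)C(C)(C)C)CC1(C)C | intermediate
26 | (E)-oct-2-enoic acid | CCCCC/C=C/C(=O)O | starting material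
27 | 9E ester acetal | CCCCC/C=C/C(=O)OC\C(=C/C(OC)OC)C(=O)CC1=C(C)C[C@@H](O[Si](C)(C)C(C)(C)C)CC1(C)C | intermediate
28 | 9E keto aldehyde with the octenoate | CCCCC/C=C/C(=O)OC\C(=C/C=O)C(=O)CC1=C(C)C[C@@H](O[Si](C)(C)C(C)(C)C)CC1(C)C | intermediate
29 | 3,3'-bis-O-TBS ether of the target | CCCCC/C=C/C(=O)OC\C(=C/C=C/C(C)=C/C=C/C=C(C)/C=C/C=C(C)/C=C/[C@H]1C(C)=C[C@H](O[Si](C)(C)C(C)(C)C)CC1(C)C)C(=O)CC1=C(C)C[C@@H](O[Si](C)(C)C(C)(C)C)CC1(C)C | intermediate
30 | (3R,3'R,6'R)-3,3'-dihydroxy-19-[(2E)-oct-2-enoyloxy]-7,8-dihydro-β,ε-caroten-8-one | CCCCC/C=C/C(=O)OC\C(=C/C=C/C(C)=C/C=C/C=C(C)/C=C/C=C(C)/C=C/[C@H]1C(C)=C[C@H](O)CC1(C)C)C(=O)CC1=C(C)C[C@@H](O)CC1(C)C | target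

**Step count**

Total step count: 21. Longest linear sequence: 11 (steps 1–8, 11, 20, 21).

**Steps most likely to fail**

Step 6.
- Risk: the ionising oxirane may leak into a 1,2-hydride shift that keeps the seven-membered ring, into proton loss from the allyl cation, or into transannular capture by the C3' oxygen. The labile aldehyde may also drift into conjugation.
- Fallback (sets out from 3, returns at 7): a stepwise semipinacol rearrangement with a discrete leaving group. Opening and shift each invert C6', so the mirror-image oxirane is needed.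
- Epoxidation of 3 with the (R,R)-enantiomer of the manganese catalyst gives the (1R,7S)-epoxy enone F1.
- The reduction of step 4 gives the cis-epoxy alcohol F2, and silylation gives the silyl ether F3.
- MgBr2·OEt2 opens the oxirane at the allylic carbon with inversion to the trans-bromohydrin F4.
- Ag2CO3 in CH2Cl2 abstracts bromide from the diequatorial conformer, in which the C7'–C1' ring bond is antiperiplanar to C–Br, so the ring contracts to 7.

Step 7.
- Risk: enolisation of the doubly activated C6'–H by the phosphonate anion would cause epimerisation, a shift of the alkene into conjugation, or loss of silanol.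
- Fallback (sets out from 7, returns at 10): base-free chain extension.
- Takai olefination (CrCl2, CHI3, THF) gives the E-vinyl iodide F5.
- Stille coupling with (E)-3-(tributylstannyl)but-2-en-1-ol (Pd2(dba)3, AsPh3, NMP, rt) gives the dienol F6.
- MnO2 oxidation then gives 10.

Step 20.
- Risk: instead of adding to the aldehyde, the soft polyenyl anion may add to C10 of the doubly activated alkene and expel the C19 carboxylate, or may abstract a C7 proton.
- Fallback (sets out from 10 and 28, returns at 29): a neutral cross-coupling at the C12–C13 single bond.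
- Compound 10 is extended with 8 as in step 7 to the twenty-carbon tetraenenitrile F7, which is reduced as in step 8 to the twenty-carbon tetraenal F8.
- Horner–Wadsworth–Emmons olefination of F8 with diethyl [(E)-3-(tributylstannyl)but-2-en-1-yl]phosphonate gives the hexaenyl stannane F9.
- Takai olefination of 28, which is selective for the aldehyde over the ketone, gives the dienyl iodide F10.
- Stille coupling of F9 with F10 (Pd2(dba)3, AsPh3, NMP, rt, dark) gives 29.

**Further compounds**

F1 | step 6 | (1R,7S)-2,6,6-trimethyl-8-oxabicyclo[5.1.0]oct-2-en-4-one | CC1=CC(=O)CC(C)(C)[C@@H]2O[C@H]12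
F2 | step 6 | (1R,4R,7S)-2,6,6-trimethyl-8-oxabicyclo[5.1.0]oct-2-en-4-ol | CC1=C[C@H](O)CC(C)(C)[C@@H]2O[C@H]12
F3 | step 6 | (1R,4R,7S)-4-(tert-butyldimethylsilyloxy)-2,6,6-trimethyl-8-oxabicyclo[5.1.0]oct-2-ene | CC1=C[C@H](O[Si](C)(C)C(C)(C)C)CC(C)(C)[C@@H]2O[C@H]12
F4 | step 6 | (1S,2S,5R)-2-bromo-5-(tert-butyldimethylsilyloxy)-3,7,7-trimethylcyclohept-3-en-1-ol | CC1=C[C@H](O[Si](C)(C)C(C)(C)C)CC(C)(C)[C@H](O)[C@H]1Br
F5 | step 7 | (E)-vinyl iodide of the ε ring | I/C=C/[C@H]1C(C)=C[C@H](O[Si](C)(C)C(C)(C)C)CC1(C)C
F6 | step 7 | (2E,4E)-dienol of the ε end group | OC/C=C(C)/C=C/[C@H]1C(C)=C[C@H](O[Si](C)(C)C(C)(C)C)CC1(C)C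
F7 | step 20 | all-E twenty-carbon tetraenenitrile | N#C/C=C(C)/C=C/C=C(C)/C=C/[C@H]1C(C)=C[C@H](O[Si](C)(C)C(C)(C)C)CC1(C)C
F8 | step 20 | all-E twenty-carbon tetraenal | O=C/C=C(C)/C=C/C=C(C)/C=C/[C@H]1C(C)=C[C@H](O[Si](C)(C)C(C)(C)C)CC1(C)C
F9 | step 20 | all-E hexaenyl tributylstannane (tin on C13) | CCCC[Sn](CCCC)(CCCC)/C(C)=C/C=C/C=C(C)/C=C/C=C(C)/C=C/[C@H]1C(C)=C[C@H](O[Si](C)(C)C(C)(C)C)CC1(C)C
F10 | step 20 | (9E,11E)-dienyl iodide of the keto half (iodine on C12) | CCCCC/C=C/C(=O)OC\C(=C/C=C/I)C(=O)CC1=C(C)C[C@@H](O[Si](C)(C)C(C)(C)C)CC1(C)C
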